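Readings and results are simulated with constants of no real substance; scatter was added.

**Same charges.** A pitfall: grey carries the charges of alder, so partner over substrate as charged says that the two flasks end alike. They differ in the substrate standing while it is consumed.

| flask | substrate | partner | second catalyst | precatalyst | remark | time |
|---|---|---|---|---|---|---|
| alder | 0.20 M | 0.19 M | 3.4 mM | 0.76 mM | run made earlier |  |
| birch | 0.20 M | 0.095 M | 3.4 mM | 0.76 mM | run made earlier |  |
| ash | 0.20 M | 0.38 M | 3.4 mM | 0.76 mM | run made earlier |  |
| ochre | 0.20 M | 0.190 M | 3.4 mM | 0.76 mM | everything together at the start | 12 h |
| grey | 0.20 M (in portions, 4, over 10 h) | 0.190 M | 3.4 mM | 0.76 mM | first portion at the start, last at 10 h | 12 h |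
| green | 0.20 M (fed, over 10 h) | 0.190 M | 3.4 mM | 0.76 mM | all else is in the flask from the start; the feed brings no volume worth counting | 12 h |
| violet | 0.20 M | 0.190 M (fed, over 10 h) | 3.4 mM | 0.76 mM | all else is in the flask from the start; the feed brings no volume worth counting | 12 h |

- alder (time / h: target / %, side product / %, substrate / %): 0.500: 2, 0, 95; 1.33: 1, 2, 92; 2.50: 6, 3, 81; 4.00: 18, 10, 57; 6.00: 31, 23, 36; 8.00: 40, 24, 24
- birch (time / h: target / %, side product / %, substrate / %): 1.50: 4, 2, 96; 3.00: 4, 2, 81; 5.00: 10, 14, 60; 6.00: 17, 19, 55; 8.00: 22, 26, 34; 10.0: 28, 34, 21
- ash (time / h: target / %, side product / %, substrate / %): 1.50: 3, 4, 85; 3.00: 22, 7, 63; 5.00: 37, 14, 38; 6.00: 45, 17, 27; 8.00: 59, 15, 15; 10.0: 66, 19, 12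

(each reading ± 2 percentage points)

- the best flask by share of target in target plus side product; "all alike" if 1.5 percentage points covers them all (ochre / grey / green / violet / all alike)
- share of target in target plus side product at the end, ochre
- share of target in target plus side product at the end, grey
- share of target in target plus side product at the end, green
- share of target in target plus side product at the end, violet

- in percentages every species weighs as the substrate in it: one side product counts as two
- the earlier runs were read with a standard deviation of 2 percentage points

**Split factor.** Alder reads 1.75 at 8.00 h, birch 1.73 and ash 1.83 at 10.0 h, for target over side product times substrate charge over partner charge. This is the split factor σ, a selectivity factor. Across these partner charges it moves little.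

**Fraction left.** One side product holds two substrate units, so this reckoning takes target over side product as inverse to the standing substrate. Averaged over the substrate consumed, alder's level is the mean of its start and its last reading, 62.0% of the charge. Alder's readings from 4.00 h to 8.00 h give a loss constant k of 0.216 /h.

Grey's portions stand 3.33 h apart, and 48.6% survives each gap. Its level, counted from zero, therefore peaks at 25.0%, 37.2%, 43.1% and 45.9%, and 64.9% of the last peak survives to 12 h. Averaged over the substrate consumed, each falling stretch counts at the mean of its two ends, so grey's level comes to 29.7%. Grey thus works at less substrate than alder, a gain of 2.09. Green's level climbs towards the 46.2% at which feed matches loss, reaches 40.9% when the feed ends at 10 h, and then falls as grey's does. Averaged the same way it comes to 32.4%, above grey.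

So this reckoning gives grey 77.7% and green 76.1%, with grey best. Ochre, alder's recipe, takes alder's 62.5%. Violet doses partner, which this reckoning does not cover.

**Forecast.** The forecast names green as best, with 66%, 72%, 74% and 44% for ochre, grey, green and violet, holding “side second order in substrate”.

**Result.** The best flask is grey: ochre ends at 67.8%, grey at 74.7%, green at 72.7% and violet at 58.2%.

    substrate + free catalyst → free catalyst + open intermediate (k = 5.27 /M/min)
    second catalyst + open intermediate ⇌ catalyst intermediate (K = 10.0 /M, k = 10.8 /M/min)
    partner + catalyst intermediate → second catalyst + target (k = 3.29 /M/min)
    substrate + open intermediate → side product (k = 0.0263 /M/min)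
    partner + precatalyst → free catalyst + spent reagent (k = 0.0307 /M/min)

**Thin partner.** Grey's share means a σ of 3.12, which is 1.78 times alder's, against the reckoned gain of 2.09. The neighbour flask has grey's recipe with 0.076 M of partner. The same σ, gain and charges give it 58.2%, and it ends at 48.7%. Its target stands at 22.7% and its side product at 23.9%. Substrate, at 34.1%, is the largest holder of the charge.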